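all flasks: left-handed substrate 0.050 M; right-handed substrate 0.050 M

|  | gas | free catalyst | remark | time |
|---|---|---|---|---|
| Monday's | 5 mM (held) | 7 mM | run made earlier |  |
| Saturday's | 5 mM (held) | 11 mM | run made earlier |  |
| flask | 5.0 mM (held) | 5.0 mM |  | 15 h |

- Monday's (time / h: left-handed product / %, right-handed product / %): 1.33: 14.7, 8.9; 2.00: 21.8, 12.1; 3.00: 30.2, 17.1; 5.00: 41.4, 22.7; 8.00: 50.1, 28.8; 12.0: 58.3, 32.6; 20.0: 62.5, 35.5
- Saturday's (time / h: left-handed product / %, right-handed product / %): 1.33: 21.7, 11.6; 2.00: 28.1, 16.8; 3.00: 37.6, 21.3; 5.00: 49.6, 28.2; 8.00: 56.5, 33.2; 12.0: 61.0, 35.8; 20.0: 62.3, 36.9

(each reading ± 0.5 percentage points)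

- left-handed product and right-handed product together, in percent of the left-handed substrate and right-handed substrate charged together, at 15 h
- excess of left-handed product over right-handed product in the product at 15 h
- whether the exchange between left-handed substrate and right-handed substrate keeps pace with the reaction: how far the product's excess at 15 h gets from its value without exchange to its value with instant exchange (above 80 % keeps pace, below 20 % hardly takes part, else lags behind)

- free catalyst is single-handed; left-handed substrate and right-handed substrate are mirror images of each other, charged as a racemate, each of them at the stated concentration
- what was read earlier has a scatter of 0.5 percentage points, one standard deviation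
- at the start none of the gas is in solution
- an excess is the difference of the two amounts in percent of their sum
- an excess is below zero if the other one leads

- Rate constants are out of sight here, so the readings have to stand in for them, starting from the end state. A racemate wholly converted without exchange gives equal products, an excess of zero.
- At 20.0 h, both runs have turned nearly all of the substrates into product, yet the excess E stands at 27.6 % in Monday's run and 25.6 % in Saturday's. So exchange is at work in both.
- Saturday's flask has converted more than Monday's by 3.00 h and ends with less excess.
- That loss, the catalyst toll T, is the excess given up between Monday's charge and Saturday's: 1.9 percentage points. It rests on two readings from each run, each with a scatter of 0.5 points, so it is a reading too.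
- First way: the flask's charge of 5.0 mM lies below Monday's by half of that span, so E should be 28.5 %.
- Second way: the pooled readings up to 3.00 h, where the selectivity factor shows before the substrates have drawn far apart, give 27.4 %.
- The two part by 1.1 points. The pooled figure mixes both charges and cannot see the catalyst, so 28.5 % is the number to commit to, with exchange keeping pace. Its risk is the toll itself, for the correction of 0.90 points drawn from it stands against a scatter of 0.5 points on each reading behind it.
- The forecast gives 90 %, 27.5 % and "keeps pace", holding that “the substrates interconvert fast compared with reaction”.
- The flask gives 88.3 % and 28.8 %, and exchange keeps pace, 86 % of the way to the value with instant exchange.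

    2 free catalyst → spent catalyst (k = 8.10 × 10⁻⁴ M⁻¹ s⁻¹)
    left-handed substrate ⇌ right-handed substrate (k = 1.80 × 10⁻⁴ s⁻¹)
    partner + free catalyst + left-handed substrate → free catalyst + left-handed product (k = 2.70 M⁻² s⁻¹)
    gas ⇌ partner, rate k4*(csat - [partner]) (kL = 0.00650 s⁻¹)
    partner + free catalyst + right-handed substrate → free catalyst + right-handed product (k = 1.40 M⁻² s⁻¹)

- At 15.0 h in the flask, the step to left-handed product uses left-handed substrate at 0.26 times the rate of the exchange step, forward direction alone. The remaining substrates stand at an excess of right-handed substrate of 3.60 % at 7.50 h. For the neighbour flask charged with 0.0085 M of free catalyst, the toll gives 26.8 %, and that flask holds 27.3 %.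

The data are calculated with made-up constants; scatter was added.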